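**Retrosynthetic overview**
1. 23 ⇐ 19: the end-game is functional-group work only (C-3 carbinol → ketone, silyl ether → acetate, allyl ester → acid). Labdane numbering is used for the bicycle; acyclic compounds are numbered from the ester carbon.
2. 19 ⇐ 18: ring A, then ring B (bonds C4–C5, then C9–C10), are closed in one epoxide-initiated cation–olefin cascade on the complete C20 chain. This mirrors the presumed biogenesis from an all-cis polyprenyl precursor; the conjugated ester alkene stays out, and loss of H from C-17 ends the cascade.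
3. Stereochemical logic (all-chair, anti additions): 10Z alkene → cis ring fusion; 6Z alkene → C-9 chain cis to CH3-10; E-CH2O on the epoxide → CH2O trans to CH3-10; (14S,15S)-epoxide → absolute configuration.
4. 18 ⇐ 15: terminal allylic hydroxylation (SeO2), then Sharpless epoxidation.
5. 15 ⇐ 1: three iterative syn-carbocuprations of propyne (trapped twice with oxirane, once with CO2) build the all-Z chain.

Assumption: the SMILES is taken literally, (4R,5S,9S,10R), i.e. a cis-fused decalin with H-5, CH3-10, CH3-4 and the C-9 chain on one face and CH2OAc on the other, and a 13Z acid.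

**Route**

Step 1
Reactants: 1 5-bromo-2-methylpent-2-ene; 2 propyne; 3 oxirane
Product: 6 (3Z)-4,8-dimethylnona-3,7-dien-1-ol, via Grignard reagent 4 (not isolated), via alkenylcopper 5 (not isolated)
Conditions: Mg, Et2O, 35 °C; CuBr·SMe2, Et2O/Me2S, −45 °C; 2, −25 °C; LiC≡C-n-Pr, HMPA, 3, −45 → 0 °C; H2O
Reagents that add atoms: none
Why: Normant carbocupration: after transmetalation of 4 to copper, the alkyl group and copper add syn across propyne (copper on the terminal carbon) to give 5, whose pentynyl cuprate opens oxirane with retention at the alkenyl carbon, so the chain and the CH2CH2OH arm end up cis and the new trisubstituted alkene is Z.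

Step 2
Reactants: 6 (3Z)-4,8-dimethylnona-3,7-dien-1-ol
Product: 7 (6Z)-9-bromo-2,6-dimethylnona-2,6-diene
Conditions: CBr4, PPh3, CH2Cl2, 0 °C
Reagents that add atoms: tetrabromomethane, BrC(Br)(Br)Br
Why: Appel bromination of a primary homoallylic alcohol is an SN2 displacement of the oxyphosphonium group under neutral conditions, so the Z alkene is untouched and no stereocentre is involved.

Step 3
Reactants: 7 (6Z)-9-bromo-2,6-dimethylnona-2,6-diene; 2 propyne; 3 oxirane
Product: 10 (3Z,7Z)-4,8,12-trimethyltrideca-3,7,11-trien-1-ol, via Grignard reagent 8 (not isolated), via alkenylcopper 9 (not isolated)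
Conditions: Mg, Et2O, 35 °C; CuBr·SMe2, Et2O/Me2S, −45 °C; 2, −25 °C; LiC≡C-n-Pr, HMPA, 3, −45 → 0 °C; H2O
Reagents that add atoms: none
Why: A second Normant carbocupration of propyne followed by oxirane opening, again a syn addition with retention in the trapping, sets the second Z alkene (the one that later fixes C-9).

Step 4
Reactants: 10 (3Z,7Z)-4,8,12-trimethyltrideca-3,7,11-trien-1-ol
Product: 11 (6Z,10Z)-13-bromo-2,6,10-trimethyltrideca-2,6,10-triene
Conditions: CBr4, PPh3, CH2Cl2, 0 °C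
Reagents that add atoms: tetrabromomethane, BrC(Br)(Br)Br
Why: Appel bromination as in step 2, neutral and without effect on the two Z alkenes.

Step 5
Reactants: 11 (6Z,10Z)-13-bromo-2,6,10-trimethyltrideca-2,6,10-triene; 2 propyne
Product: 15 prop-2-en-1-yl (2Z,6Z,10Z)-3,7,11,15-tetramethylhexadeca-2,6,10,14-tetraenoate, via Grignard reagent 12 (not isolated), via alkenylcopper 13 (not isolated), via copper carboxylate 14 (not isolated)
Conditions: Mg, Et2O/THF, 35 °C; CuBr·SMe2, Et2O/Me2S, −45 °C; 2, −25 °C; CO2 (1 atm), HMPA, P(OEt)3 (cat.), −40 → 20 °C; allyl bromide, 40 °C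
Reagents that add atoms: carbon dioxide, O=C=O; allyl bromide, C=CCBr
Why: A third Normant carbocupration gives 13, which is carboxylated with retention to the (2Z)-carboxylate 14 and then O-allylated in the same flask (SN2 on allyl bromide), so the future 13Z acid geometry is fixed and the acid is masked as an ester that can be removed under neutral conditions.

Step 6
Reactants: 15 prop-2-en-1-yl (2Z,6Z,10Z)-3,7,11,15-tetramethylhexadeca-2,6,10,14-tetraenoate
Product: 16 prop-2-en-1-yl (2Z,6Z,10Z,14E)-16-hydroxy-3,7,11,15-tetramethylhexadeca-2,6,10,14-tetraenoate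
Conditions: SeO2 (0.3 equiv), t-BuOOH, salicylic acid (cat.), CH2Cl2, 0 → 20 °C, stopped at partial conversion
Reagents that add atoms: selenium dioxide, O=[Se]=O (catalytic oxygen carrier); tert-butyl hydroperoxide, CC(C)(C)OO (terminal oxidant)
Why: Catalytic SeO2/t-BuOOH allylic oxidation (ene reaction, then [2,3]-sigmatropic shift) hydroxylates the (E)-methyl of the terminal isopropylidene group, the least hindered trisubstituted alkene, while the conjugated 2,3-alkene is deactivated, giving the E allylic alcohol that serves both as the epoxidation handle and as the future CH2OAc carbon.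

Step 7
Reactants: 16 prop-2-en-1-yl (2Z,6Z,10Z,14E)-16-hydroxy-3,7,11,15-tetramethylhexadeca-2,6,10,14-tetraenoate
Product: 18 prop-2-en-1-yl (2Z,6Z,10Z)-13-[(2S,3S)-3-({[tert-butyl(dimethyl)silyl]oxy}methyl)-3-methyloxiran-2-yl]-3,7,11-trimethyltrideca-2,6,10-trienoate, via epoxy alcohol 17 (not isolated)
Conditions: Ti(OiPr)4 (10 mol %), L-(+)-diethyl tartrate (12 mol %), t-BuOOH (1.3 equiv), 4 Å MS, CH2Cl2, −20 °C; then imidazole, TBSCl, −20 → 0 °C
Reagents that add atoms: tert-butyl hydroperoxide, CC(C)(C)OO; tert-butyl(chloro)dimethylsilane, CC(C)(C)[Si](C)(C)Cl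
Why: Katsuki–Sharpless asymmetric epoxidation touches only the allylic-alcohol alkene and, with L-(+)-diethyl tartrate, gives the (2S,3S)-epoxy alcohol 17 as it does for other E allylic alcohols (14S,15S in chain numbering), which sets the absolute configuration of the whole ring system, and silylation in the same flask supplies a protecting group that cannot act as a neighbouring group in the cationic step.

Step 8
Reactants: 18 prop-2-en-1-yl (2Z,6Z,10Z)-13-[(2S,3S)-3-({[tert-butyl(dimethyl)silyl]oxy}methyl)-3-methyloxiran-2-yl]-3,7,11-trimethyltrideca-2,6,10-trienoate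
Product: 19 prop-2-en-1-yl (2Z)-5-[(1S,4aS,5R,6S,8aR)-5-({[tert-butyl(dimethyl)silyl]oxy}methyl)-6-hydroxy-5,8a-dimethyl-2-methylidenedecahydronaphthalen-1-yl]-3-methylpent-2-enoate
Conditions: MeAlCl2 (2.5 equiv), CH2Cl2, −78 °C; then aq. NaHCO3
Reagents that add atoms: none
Why: Proposed new method: an epoxide-initiated cation–olefin bicyclization following the Stork–Eschenmoser course (closest known chemistry: MeAlCl2-promoted cyclizations of epoxy polyprenoids and Z-allylsilane-terminated epoxy-triene cyclizations giving 9,10-syn labdanes), in which the activated epoxide is opened at C-4 with inversion by the 10Z alkene through a chair (equatorial O–Al and CH2OSi, axial CH3), anti addition across that Z alkene puts H-5 and CH3-10 cis, the 6Z alkene closes ring B through a second chair with the side chain axial (C-9 chain cis to CH3-10), the conjugated ester alkene is too electron-poor to take part, and the C-8 cation, whose neighbouring H-9 is equatorial and misaligned, loses a proton from C-17 to the Al–CH3 group to leave the exocyclic alkene, so C-4, C-5, C-9 and C-10 are all set from the epoxide in one step.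

Step 9
Reactants: 19 prop-2-en-1-yl (2Z)-5-[(1S,4aS,5R,6S,8aR)-5-({[tert-butyl(dimethyl)silyl]oxy}methyl)-6-hydroxy-5,8a-dimethyl-2-methylidenedecahydronaphthalen-1-yl]-3-methylpent-2-enoate
Product: 20 prop-2-en-1-yl (2Z)-5-[(1S,4aS,5R,8aR)-5-({[tert-butyl(dimethyl)silyl]oxy}methyl)-5,8a-dimethyl-2-methylidene-6-oxodecahydronaphthalen-1-yl]-3-methylpent-2-enoate
Conditions: Dess–Martin periodinane, pyridine, CH2Cl2, 0 → 20 °C
Reagents that add atoms: none
Why: Dess–Martin oxidation converts the hindered C-3 carbinol into the ketone under buffered conditions that leave the exocyclic alkene, silyl ether and allyl ester alone, and since C-4 is quaternary nothing can epimerize while the now superfluous C-3 stereocentre is erased.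

Step 10
Reactants: 20 prop-2-en-1-yl (2Z)-5-[(1S,4aS,5R,8aR)-5-({[tert-butyl(dimethyl)silyl]oxy}methyl)-5,8a-dimethyl-2-methylidene-6-oxodecahydronaphthalen-1-yl]-3-methylpent-2-enoate
Product: 22 prop-2-en-1-yl (2Z)-5-[(1S,4aS,5R,8aR)-5-(acetoxymethyl)-5,8a-dimethyl-2-methylidene-6-oxodecahydronaphthalen-1-yl]-3-methylpent-2-enoate, via hydroxy ketone 21 (not isolated)
Conditions: HF·pyridine, pyridine, THF, 0 → 20 °C; then Ac2O, DMAP, 0 °C
Reagents that add atoms: acetic anhydride, CC(=O)OC(C)=O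
Why: Buffered HF·pyridine cleaves the primary silyl ether to the β-hydroxy ketone 21 without retro-aldol cleavage, and DMAP-catalysed acylation with acetic anhydride in the same flask installs the acetate only after the cationic step, where it could have acted as a neighbouring group.

Step 11
Reactants: 22 prop-2-en-1-yl (2Z)-5-[(1S,4aS,5R,8aR)-5-(acetoxymethyl)-5,8a-dimethyl-2-methylidene-6-oxodecahydronaphthalen-1-yl]-3-methylpent-2-enoate
Product: 23 (2Z)-5-[(1S,4aS,5R,8aR)-5-(acetoxymethyl)-5,8a-dimethyl-2-methylidene-6-oxodecahydronaphthalen-1-yl]-3-methylpent-2-enoic acid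
Conditions: Pd(PPh3)4 (5 mol %), morpholine, THF, 20 °C; then aq. citric acid
Reagents that add atoms: none
Why: Tsuji–Trost deallylation, in which zerovalent palladium ionizes the allyl ester to a π-allyl complex that morpholine traps, frees the acid at room temperature without touching the acetate, the ketone, the exocyclic alkene or the Z geometry of the enoic acid.

**Compound list**
1 | 5-bromo-2-methylpent-2-ene | CC(C)=CCCBr | starting material
2 | propyne | CC#C | starting material
3 | oxirane | C1CO1 | starting material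
4 | (4-methylpent-3-en-1-yl)magnesium bromide | CC(C)=CCC[Mg]Br | intermediate
5 | [(1Z)-2,6-dimethylhepta-1,5-dien-1-yl]copper | CC(C)=CCC/C(C)=C\[Cu] | intermediate
6 | (3Z)-4,8-dimethylnona-3,7-dien-1-ol | CC(C)=CCC/C(C)=C\CCO | intermediate
7 | (6Z)-9-bromo-2,6-dimethylnona-2,6-diene | CC(C)=CCC/C(C)=C\CCBr | intermediate
8 | [(3Z)-4,8-dimethylnona-3,7-dien-1-yl]magnesium bromide | CC(C)=CCC/C(C)=C\CC[Mg]Br | intermediate
9 | [(1Z,5Z)-2,6,10-trimethylundeca-1,5,9-trien-1-yl]copper | CC(C)=CCC/C(C)=C\CC/C(C)=C\[Cu] | intermediate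
10 | (3Z,7Z)-4,8,12-trimethyltrideca-3,7,11-trien-1-ol | CC(C)=CCC/C(C)=C\CC/C(C)=C\CCO | intermediate
11 | (6Z,10Z)-13-bromo-2,6,10-trimethyltrideca-2,6,10-triene | CC(C)=CCC/C(C)=C\CC/C(C)=C\CCBr | intermediate
12 | [(3Z,7Z)-4,8,12-trimethyltrideca-3,7,11-trien-1-yl]magnesium bromide | CC(C)=CCC/C(C)=C\CC/C(C)=C\CC[Mg]Br | intermediate
13 | [(1Z,5Z,9Z)-2,6,10,14-tetramethylpentadeca-1,5,9,13-tetraen-1-yl]copper | CC(C)=CCC/C(C)=C\CC/C(C)=C\CC/C(C)=C\[Cu] | intermediate
14 | copper (2Z,6Z,10Z)-3,7,11,15-tetramethylhexadeca-2,6,10,14-tetraenoate (RCO2Cu, monovalent copper) | CC(C)=CCC/C(C)=C\CC/C(C)=C\CC/C(C)=C\C(=O)O[Cu] | intermediate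
15 | prop-2-en-1-yl (2Z,6Z,10Z)-3,7,11,15-tetramethylhexadeca-2,6,10,14-tetraenoate | CC(C)=CCC/C(C)=C\CC/C(C)=C\CC/C(C)=C\C(=O)OCC=C | intermediate
16 | prop-2-en-1-yl (2Z,6Z,10Z,14E)-16-hydroxy-3,7,11,15-tetramethylhexadeca-2,6,10,14-tetraenoate | OC/C(C)=C/CC/C(C)=C\CC/C(C)=C\CC/C(C)=C\C(=O)OCC=C | intermediate
17 | prop-2-en-1-yl (2Z,6Z,10Z)-13-[(2S,3S)-3-(hydroxymethyl)-3-methyloxiran-2-yl]-3,7,11-trimethyltrideca-2,6,10-trienoate | OC[C@]1(C)O[C@H]1CC/C(C)=C\CC/C(C)=C\CC/C(C)=C\C(=O)OCC=C | intermediate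
18 | prop-2-en-1-yl (2Z,6Z,10Z)-13-[(2S,3S)-3-({[tert-butyl(dimethyl)silyl]oxy}methyl)-3-methyloxiran-2-yl]-3,7,11-trimethyltrideca-2,6,10-trienoate | CC(C)(C)[Si](C)(C)OC[C@]1(C)O[C@H]1CC/C(C)=C\CC/C(C)=C\CC/C(C)=C\C(=O)OCC=C | intermediate
19 | prop-2-en-1-yl (2Z)-5-[(1S,4aS,5R,6S,8aR)-5-({[tert-butyl(dimethyl)silyl]oxy}methyl)-6-hydroxy-5,8a-dimethyl-2-methylidenedecahydronaphthalen-1-yl]-3-methylpent-2-enoate (labdane 3S,4R,5S,9S,10R) | C=C1CC[C@H]2[C@](C)(CC[C@H](O)[C@@]2(C)CO[Si](C)(C)C(C)(C)C)[C@H]1CC/C(C)=C\C(=O)OCC=C | intermediate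
20 | prop-2-en-1-yl (2Z)-5-[(1S,4aS,5R,8aR)-5-({[tert-butyl(dimethyl)silyl]oxy}methyl)-5,8a-dimethyl-2-methylidene-6-oxodecahydronaphthalen-1-yl]-3-methylpent-2-enoate | C=C1CC[C@H]2[C@](C)(CCC(=O)[C@@]2(C)CO[Si](C)(C)C(C)(C)C)[C@H]1CC/C(C)=C\C(=O)OCC=C | intermediate
21 | prop-2-en-1-yl (2Z)-5-[(1S,4aS,5R,8aR)-5-(hydroxymethyl)-5,8a-dimethyl-2-methylidene-6-oxodecahydronaphthalen-1-yl]-3-methylpent-2-enoate | C=C1CC[C@H]2[C@](C)(CCC(=O)[C@@]2(C)CO)[C@H]1CC/C(C)=C\C(=O)OCC=C | intermediate
22 | prop-2-en-1-yl (2Z)-5-[(1S,4aS,5R,8aR)-5-(acetoxymethyl)-5,8a-dimethyl-2-methylidene-6-oxodecahydronaphthalen-1-yl]-3-methylpent-2-enoate | C=C1CC[C@H]2[C@](C)(CCC(=O)[C@@]2(C)COC(C)=O)[C@H]1CC/C(C)=C\C(=O)OCC=C | intermediate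
23 | (2Z)-5-[(1S,4aS,5R,8aR)-5-(acetoxymethyl)-5,8a-dimethyl-2-methylidene-6-oxodecahydronaphthalen-1-yl]-3-methylpent-2-enoic acid (CNP0243698.1; labdane 4R,5S,9S,10R) | C=C1CC[C@H]2[C@](C)(CCC(=O)[C@@]2(C)COC(C)=O)[C@H]1CC/C(C)=C\C(=O)O | target

**Step count and risks**

Total: 11 steps. Longest linear sequence: 11 steps (fully linear from 1). The three steps most likely to fail, in order of risk, are step 8, step 6 and step 5; the fallbacks are given in route order.

Step 5. Three operations are telescoped on the most valuable organometallic, and either the carboxylation of 13 or the O-allylation of 14 may be incomplete. The fallback sets out from 11 and comes back at 15, replacing carboxylation/alkylation by acylation of an alkenyllithium. Alkenylcopper 13 is made as before but quenched with I2, which gives (1Z,5Z,9Z)-1-iodo-2,6,10,14-tetramethylpentadeca-1,5,9,13-tetraene F1 with retention. This stable iodide is purified and converted with t-BuLi (2 equiv, Et2O, −78 °C) into [(1Z,5Z,9Z)-2,6,10,14-tetramethylpentadeca-1,5,9,13-tetraen-1-yl]lithium F2, and allyl chloroformate then gives 15.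

Step 6. In the all-Z chain each internal alkene also carries an (E)-methyl group, so SeO2 may not single out the terminal one as cleanly as in all-E polyprenoids, and yields at partial conversion are moderate at best. The fallback sets out from 1 and comes back at 16, doing the allylic oxidation first, where there is only one alkene. SeO2/t-BuOOH on 1 gives (2E)-5-bromo-2-methylpent-2-en-1-ol F3, and TBSCl/imidazole gives its TBS ether F4. The operations of steps 1 to 4 then give in turn C11 alcohol F5, C11 bromide F6, C16 alcohol F7 and C16 bromide F8. The conditions of step 5 give silyl-protected allyl ester F9, and n-Bu4NF/AcOH removes the silyl group to give 16.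

Step 8. A plain trisubstituted alkene is a weak and unselective terminator: the cascade may stop after ring A, or the C-8 cation may lose a ring proton and give endocyclic isomers of 19 that have to be removed on AgNO3-impregnated silica. The fallback replaces proton loss by an allylsilane terminator; it sets out from 1, shares F3 to F6 with the fallback for step 6, and comes back at 19. C11 bromide F6 is taken through the conditions of step 3 with 3-(trimethylsilyl)propyne in place of 2, which gives C16 allylsilane alcohol F10 with the chain again cis to the CH2CH2OH arm. Appel bromination gives allylsilane bromide F11, and the conditions of step 5 give allylsilane allyl ester F12. n-Bu4NF/AcOH gives allylic alcohol F13, and the conditions of step 7 give epoxy alcohol F14 (not isolated) and epoxy silyl ether F15. SnCl4 (CH2Cl2, −78 °C) then closes both rings, and the β-silyl cation at C-8 loses the Me3Si group, so the 8(17)-alkene of 19 is formed regiospecifically. The oxidation must precede the silane, because SeO2 would attack an allylsilane.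

Further compounds
F1 | step 5 | (1Z,5Z,9Z)-1-iodo-2,6,10,14-tetramethylpentadeca-1,5,9,13-tetraene | CC(C)=CCC/C(C)=C\CC/C(C)=C\CC/C(C)=C\I
F2 | step 5 | [(1Z,5Z,9Z)-2,6,10,14-tetramethylpentadeca-1,5,9,13-tetraen-1-yl]lithium | CC(C)=CCC/C(C)=C\CC/C(C)=C\CC/C(C)=C\[Li]
F3 | step 6 | (2E)-5-bromo-2-methylpent-2-en-1-ol | OC/C(C)=C/CCBr
F4 | step 6 | {[(2E)-5-bromo-2-methylpent-2-en-1-yl]oxy}(tert-butyl)dimethylsilane | CC(C)(C)[Si](C)(C)OC/C(C)=C/CCBr
F5 | step 6 | (3Z,7E)-9-{[tert-butyl(dimethyl)silyl]oxy}-4,8-dimethylnona-3,7-dien-1-ol | CC(C)(C)[Si](C)(C)OC/C(C)=C/CC/C(C)=C\CCO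
F6 | step 6 | {[(2E,6Z)-9-bromo-2,6-dimethylnona-2,6-dien-1-yl]oxy}(tert-butyl)dimethylsilane | CC(C)(C)[Si](C)(C)OC/C(C)=C/CC/C(C)=C\CCBr
F7 | step 6 | (3Z,7Z,11E)-13-{[tert-butyl(dimethyl)silyl]oxy}-4,8,12-trimethyltrideca-3,7,11-trien-1-ol | CC(C)(C)[Si](C)(C)OC/C(C)=C/CC/C(C)=C\CC/C(C)=C\CCO
F8 | step 6 | {[(2E,6Z,10Z)-13-bromo-2,6,10-trimethyltrideca-2,6,10-trien-1-yl]oxy}(tert-butyl)dimethylsilane | CC(C)(C)[Si](C)(C)OC/C(C)=C/CC/C(C)=C\CC/C(C)=C\CCBr
F9 | step 6 | prop-2-en-1-yl (2Z,6Z,10Z,14E)-16-{[tert-butyl(dimethyl)silyl]oxy}-3,7,11,15-tetramethylhexadeca-2,6,10,14-tetraenoate | CC(C)(C)[Si](C)(C)OC/C(C)=C/CC/C(C)=C\CC/C(C)=C\CC/C(C)=C\C(=O)OCC=C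
F10 | step 8 | (3E,7Z,11E)-13-{[tert-butyl(dimethyl)silyl]oxy}-8,12-dimethyl-4-[(trimethylsilyl)methyl]trideca-3,7,11-trien-1-ol | CC(C)(C)[Si](C)(C)OC/C(C)=C/CC/C(C)=C\CC/C(C[Si](C)(C)C)=C\CCO
F11 | step 8 | {[(2E,6Z,10E)-13-bromo-2,6-dimethyl-10-[(trimethylsilyl)methyl]trideca-2,6,10-trien-1-yl]oxy}(tert-butyl)dimethylsilane | CC(C)(C)[Si](C)(C)OC/C(C)=C/CC/C(C)=C\CC/C(C[Si](C)(C)C)=C\CCBr
F12 | step 8 | prop-2-en-1-yl (2Z,6E,10Z,14E)-16-{[tert-butyl(dimethyl)silyl]oxy}-3,11,15-trimethyl-7-[(trimethylsilyl)methyl]hexadeca-2,6,10,14-tetraenoate | CC(C)(C)[Si](C)(C)OC/C(C)=C/CC/C(C)=C\CC/C(C[Si](C)(C)C)=C\CC/C(C)=C\C(=O)OCC=C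
F13 | step 8 | prop-2-en-1-yl (2Z,6E,10Z,14E)-16-hydroxy-3,11,15-trimethyl-7-[(trimethylsilyl)methyl]hexadeca-2,6,10,14-tetraenoate | OC/C(C)=C/CC/C(C)=C\CC/C(C[Si](C)(C)C)=C\CC/C(C)=C\C(=O)OCC=C
F14 | step 8 | prop-2-en-1-yl (2Z,6E,10Z)-13-[(2S,3S)-3-(hydroxymethyl)-3-methyloxiran-2-yl]-3,11-dimethyl-7-[(trimethylsilyl)methyl]trideca-2,6,10-trienoate | OC[C@]1(C)O[C@H]1CC/C(C)=C\CC/C(C[Si](C)(C)C)=C\CC/C(C)=C\C(=O)OCC=C
F15 | step 8 | prop-2-en-1-yl (2Z,6E,10Z)-13-[(2S,3S)-3-({[tert-butyl(dimethyl)silyl]oxy}methyl)-3-methyloxiran-2-yl]-3,11-dimethyl-7-[(trimethylsilyl)methyl]trideca-2,6,10-trienoate | CC(C)(C)[Si](C)(C)OC[C@]1(C)O[C@H]1CC/C(C)=C\CC/C(C[Si](C)(C)C)=C\CC/C(C)=C\C(=O)OCC=C
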